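The Ca–Cb bond of dioxane ring B, which joins two oxygen-bearing benzylic carbons (Ca carries catechol ring C, Cb resorcinol ring D), is the disconnection. Both ring-B oxygens are placed first on a stilbene catechol (ring A): the future Cb as a benzyl ether, whose C–H is acidic, the future Ca as the acyl carbon of a ring-C benzoate. In one operation, benzylic lithiation and 6-exo attack on the ester forge Ca–Cb and close ring B as a hemiketal. Because ring C is para-oxygenated, Ca then ionises readily, and a chiral-acid transfer hydrogenation sets the cis (Ca R, Cb S) pair.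

Key step: step 9

Remarks on the chemistry:
- Ca is the ring-B carbon bearing the 3,4-dihydroxyphenyl ring C; its ring oxygen is meta to the styryl carbon of ring A. Cb bears the 3,5-dihydroxyphenyl ring D; its ring oxygen is para to the styryl carbon. The target is the cis isomer (Ca R, Cb S). TIPS = triisopropylsilyl.
- Assumption: hemiketal 15 is written ring-closed; its ring-opened keto-phenol tautomer would enter step 10 equally well.
- Assumption: the sense of induction in step 10 cannot be predicted with certainty; the (R)-acid is written, and its mirror image would be used if it proves to favour the other enantiomer.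

Step 1
Reactants: 1 3,5-dihydroxybenzaldehyde
Product: 2 3,5-bis(triisopropylsilyloxy)benzaldehyde
Conditions: TIPSCl (2.2 equiv), imidazole, DMF, rt
Reagents that add atoms: chlorotriisopropylsilane, CC(C)[Si](Cl)(C(C)C)C(C)C
Why: Imidazole-promoted silyl ether formation on both phenols; aryl TIPS ethers should survive the later basic and acidic steps and leave with fluoride at the end.

Step 2
Reactants: 2 3,5-bis(triisopropylsilyloxy)benzaldehyde
Product: 3 [3,5-bis(triisopropylsilyloxy)phenyl]methanol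
Conditions: NaBH4, MeOH–THF, 0 °C
Reagents that add atoms: none
Why: Borohydride reduction of an aryl aldehyde to the benzylic alcohol; the silyl ethers are inert.

Step 3
Reactants: 3 [3,5-bis(triisopropylsilyloxy)phenyl]methanol
Product: 4 3,5-bis(triisopropylsilyloxy)benzyl bromide
Conditions: CBr4, PPh3, CH2Cl2, 0 °C
Reagents that add atoms: carbon tetrabromide, BrC(Br)(Br)Br
Why: Appel reaction converts the primary benzylic alcohol into the bromide under neutral conditions that leave the aryl silyl ethers intact.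

Step 4
Reactants: 4 3,5-bis(triisopropylsilyloxy)benzyl bromide
Product: 5 diethyl [3,5-bis(triisopropylsilyloxy)benzyl]phosphonate
Conditions: P(OEt)3, neat, 130 °C
Reagents that add atoms: triethyl phosphite, CCOP(OCC)OCC
Why: Michaelis–Arbuzov reaction of a reactive benzylic bromide gives the phosphonate needed for the stilbene.

Step 5
Reactants: 6 3,4-dihydroxybenzaldehyde; 4 3,5-bis(triisopropylsilyloxy)benzyl bromide
Product: 7 4-{[3,5-bis(triisopropylsilyloxy)benzyl]oxy}-3-hydroxybenzaldehyde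
Conditions: NaHCO3, NaI (cat.), DMF, 40 °C
Reagents that add atoms: none
Why: Williamson etherification with a weak base should alkylate only the more acidic 4-hydroxyl (para to the formyl group), which places the future Cb on the oxygen para to the later styryl carbon.

Step 6
Reactants: 7 4-{[3,5-bis(triisopropylsilyloxy)benzyl]oxy}-3-hydroxybenzaldehyde; 5 diethyl [3,5-bis(triisopropylsilyloxy)benzyl]phosphonate
Product: 8 2-{[3,5-bis(triisopropylsilyloxy)benzyl]oxy}-5-{(E)-2-[3,5-bis(triisopropylsilyloxy)phenyl]ethenyl}phenol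
Conditions: NaH (2.2 equiv), THF, 0 °C to rt; then AcOH
Reagents that add atoms: none
Why: Horner–Wadsworth–Emmons olefination of a benzylic phosphonate with an aryl aldehyde should give the (E)-stilbene; the meta-phenoxide formed first does not deactivate the aldehyde.

Step 7
Reactants: 9 3,4-dihydroxybenzoic acid
Product: 11 3,4-bis(triisopropylsilyloxy)benzoic acid, via silyl ester 10 (not isolated)
Conditions: TIPSCl (3.3 equiv), imidazole, DMF, rt; then K2CO3, MeOH–THF–H2O, rt; aq. KHSO4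
Reagents that add atoms: chlorotriisopropylsilane, CC(C)[Si](Cl)(C(C)C)C(C)C
Why: Exhaustive silylation followed by selective hydrolysis of the silyl ester, which is far more labile than the two aryl silyl ethers, frees the carboxylic acid.

Step 8
Reactants: 8 2-{[3,5-bis(triisopropylsilyloxy)benzyl]oxy}-5-{(E)-2-[3,5-bis(triisopropylsilyloxy)phenyl]ethenyl}phenol; 11 3,4-bis(triisopropylsilyloxy)benzoic acid
Product: 12 2-{[3,5-bis(triisopropylsilyloxy)benzyl]oxy}-5-{(E)-2-[3,5-bis(triisopropylsilyloxy)phenyl]ethenyl}phenyl 3,4-bis(triisopropylsilyloxy)benzoate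
Conditions: DIC, DMAP (cat.), CH2Cl2, rt
Reagents that add atoms: none
Why: Steglich esterification acylates the remaining phenol (the oxygen meta to the styryl carbon) and so installs the future Ca as an ester carbonyl next to the benzyl ether.

Step 9
Reactants: 12 2-{[3,5-bis(triisopropylsilyloxy)benzyl]oxy}-5-{(E)-2-[3,5-bis(triisopropylsilyloxy)phenyl]ethenyl}phenyl 3,4-bis(triisopropylsilyloxy)benzoate
Product: 15 2-[3,4-bis(triisopropylsilyloxy)phenyl]-3-[3,5-bis(triisopropylsilyloxy)phenyl]-7-{(E)-2-[3,5-bis(triisopropylsilyloxy)phenyl]ethenyl}-2,3-dihydro-1,4-benzodioxin-2-ol (C2 = Ca; racemic mixture of diastereomers), via benzylic organolithium 13 (not isolated), via lithium hemiketalate 14 (not isolated)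
Conditions: LiTMP (lithium 2,2,6,6-tetramethylpiperidide, 2.5 equiv), THF, −78 to −40 °C; then AcOH, −78 °C
Reagents that add atoms: none
Why: LiTMP removes a benzylic proton of the ArO–CH2–ring D ether (the only acidic C–H, acidified by ring D and its two meta-siloxy groups and pre-complexed to the neighbouring ester carbonyl) to give 13, whose carbanion carbon Cb adds to the ester carbonyl carbon Ca on the adjacent oxygen, forming the Ca–Cb bond and lithium hemiketalate 14, which is protonated to 15 (anionic O-to-C acyl transfer in which the ester C–O bond becomes the Ca–O bond of ring B). The closest known reaction types are the Baker–Venkataraman acyl transfer, the anionic homo-Fries rearrangement and the amide-base cyclisation of 2-benzyloxybenzoates to 2-arylbenzofuran-3-ones. Ring B is closed in the 6-exo-trig mode. Ca (anomeric) and Cb (epimerisable through the ring-opened keto-phenol tautomer) are created here without control, on purpose, and both are fixed in step 10. The step needs benzylic deprotonation to win over attack on the ester and over ortho-lithiation, and acylation to outrun [1,2]-Wittig rearrangement; the hindered non-nucleophilic amide base, the low temperature and the ester trap held next to the carbanion should secure this.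

Step 10
Reactants: 15 2-[3,4-bis(triisopropylsilyloxy)phenyl]-3-[3,5-bis(triisopropylsilyloxy)phenyl]-7-{(E)-2-[3,5-bis(triisopropylsilyloxy)phenyl]ethenyl}-2,3-dihydro-1,4-benzodioxin-2-ol
Product: 17 (2R,3S)-2-[3,4-bis(triisopropylsilyloxy)phenyl]-3-[3,5-bis(triisopropylsilyloxy)phenyl]-7-{(E)-2-[3,5-bis(triisopropylsilyloxy)phenyl]ethenyl}-2,3-dihydro-1,4-benzodioxine (C2 = Ca; cis), via benzodioxin 16 (not isolated)
Conditions: (R)-3,3'-bis(2,4,6-triisopropylphenyl)-1,1'-binaphthyl-2,2'-diyl N-triflylphosphoramide (5 mol %), Hantzsch ester (diethyl 2,6-dimethyl-1,4-dihydropyridine-3,5-dicarboxylate, 1.5 equiv), 5 Å molecular sieves, toluene, −20 °C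
Reagents that add atoms: none
Why: Proposed new method: the acid dehydrates 15 to dioxin 16, which is reprotonated at Cb to give the Ca oxocarbenium ion (a para-siloxybenzyl cation stabilised by ring C, hence regioselective protonation) paired with the chiral phosphoramide anion; the two Cb-epimeric ion pairs interconvert through 16 (dynamic kinetic resolution), hydride from the Hantzsch ester should enter Ca anti to ring D on Cb, which gives the cis relation, and the chiral anion should select the ion pair leading to (Ca R, Cb S), while the stilbene is not reduced; the closest known reaction type is the chiral-phosphoric-acid transfer hydrogenation of cyclic iminium ions with Hantzsch esters, including dynamic kinetic resolution through enamine–iminium equilibration, together with chiral-anion-controlled additions to cyclic oxocarbenium ions.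

Step 11
Reactants: 17 (2R,3S)-2-[3,4-bis(triisopropylsilyloxy)phenyl]-3-[3,5-bis(triisopropylsilyloxy)phenyl]-7-{(E)-2-[3,5-bis(triisopropylsilyloxy)phenyl]ethenyl}-2,3-dihydro-1,4-benzodioxine
Product: 18 CNP0283264.2, (2R,3S)-2-(3,4-dihydroxyphenyl)-3-(3,5-dihydroxyphenyl)-7-[(E)-2-(3,5-dihydroxyphenyl)ethenyl]-2,3-dihydro-1,4-benzodioxine (C2 = Ca; cis)
Conditions: TBAF (7 equiv), AcOH (7 equiv), THF, 0 °C, under argon
Reagents that add atoms: none
Why: Fluoride desilylation of the six aryl silyl ethers, buffered with acetic acid so that each phenoxide is protonated at once, should leave the two benzylic C–O bonds, both stereocenters and the (E)-alkene untouched.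

Compound list
1 | 3,5-dihydroxybenzaldehyde | O=Cc1cc(O)cc(O)c1 | starting material
2 | 3,5-bis(triisopropylsilyloxy)benzaldehyde | O=Cc1cc(O[Si](C(C)C)(C(C)C)C(C)C)cc(O[Si](C(C)C)(C(C)C)C(C)C)c1 | intermediate
3 | [3,5-bis(triisopropylsilyloxy)phenyl]methanol | OCc1cc(O[Si](C(C)C)(C(C)C)C(C)C)cc(O[Si](C(C)C)(C(C)C)C(C)C)c1 | intermediate
4 | 3,5-bis(triisopropylsilyloxy)benzyl bromide | BrCc1cc(O[Si](C(C)C)(C(C)C)C(C)C)cc(O[Si](C(C)C)(C(C)C)C(C)C)c1 | intermediate
5 | diethyl [3,5-bis(triisopropylsilyloxy)benzyl]phosphonate | CCOP(=O)(Cc1cc(O[Si](C(C)C)(C(C)C)C(C)C)cc(O[Si](C(C)C)(C(C)C)C(C)C)c1)OCC | intermediate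
6 | 3,4-dihydroxybenzaldehyde | O=Cc1ccc(O)c(O)c1 | starting material
7 | 4-{[3,5-bis(triisopropylsilyloxy)benzyl]oxy}-3-hydroxybenzaldehyde | O=Cc1ccc(OCc2cc(O[Si](C(C)C)(C(C)C)C(C)C)cc(O[Si](C(C)C)(C(C)C)C(C)C)c2)c(O)c1 | intermediate
8 | 2-{[3,5-bis(triisopropylsilyloxy)benzyl]oxy}-5-{(E)-2-[3,5-bis(triisopropylsilyloxy)phenyl]ethenyl}phenol | Oc1cc(/C=C/c2cc(O[Si](C(C)C)(C(C)C)C(C)C)cc(O[Si](C(C)C)(C(C)C)C(C)C)c2)ccc1OCc1cc(O[Si](C(C)C)(C(C)C)C(C)C)cc(O[Si](C(C)C)(C(C)C)C(C)C)c1 | intermediate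
9 | 3,4-dihydroxybenzoic acid | OC(=O)c1ccc(O)c(O)c1 | starting material
10 | triisopropylsilyl 3,4-bis(triisopropylsilyloxy)benzoate | CC(C)[Si](OC(=O)c1ccc(O[Si](C(C)C)(C(C)C)C(C)C)c(O[Si](C(C)C)(C(C)C)C(C)C)c1)(C(C)C)C(C)C | intermediate
11 | 3,4-bis(triisopropylsilyloxy)benzoic acid | OC(=O)c1ccc(O[Si](C(C)C)(C(C)C)C(C)C)c(O[Si](C(C)C)(C(C)C)C(C)C)c1 | intermediate
12 | 2-{[3,5-bis(triisopropylsilyloxy)benzyl]oxy}-5-{(E)-2-[3,5-bis(triisopropylsilyloxy)phenyl]ethenyl}phenyl 3,4-bis(triisopropylsilyloxy)benzoate | O=C(Oc1cc(/C=C/c2cc(O[Si](C(C)C)(C(C)C)C(C)C)cc(O[Si](C(C)C)(C(C)C)C(C)C)c2)ccc1OCc1cc(O[Si](C(C)C)(C(C)C)C(C)C)cc(O[Si](C(C)C)(C(C)C)C(C)C)c1)c1ccc(O[Si](C(C)C)(C(C)C)C(C)C)c(O[Si](C(C)C)(C(C)C)C(C)C)c1 | intermediate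
13 | benzylic organolithium of 12 (lithium on the OCH carbon, the future Cb) | O=C(Oc1cc(/C=C/c2cc(O[Si](C(C)C)(C(C)C)C(C)C)cc(O[Si](C(C)C)(C(C)C)C(C)C)c2)ccc1OC([Li])c1cc(O[Si](C(C)C)(C(C)C)C(C)C)cc(O[Si](C(C)C)(C(C)C)C(C)C)c1)c1ccc(O[Si](C(C)C)(C(C)C)C(C)C)c(O[Si](C(C)C)(C(C)C)C(C)C)c1 | intermediate
14 | lithium hemiketalate (lithium 2-olate of 15) | [Li]OC1(c2ccc(O[Si](C(C)C)(C(C)C)C(C)C)c(O[Si](C(C)C)(C(C)C)C(C)C)c2)Oc2cc(/C=C/c3cc(O[Si](C(C)C)(C(C)C)C(C)C)cc(O[Si](C(C)C)(C(C)C)C(C)C)c3)ccc2OC1c1cc(O[Si](C(C)C)(C(C)C)C(C)C)cc(O[Si](C(C)C)(C(C)C)C(C)C)c1 | intermediate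
15 | 2-[3,4-bis(triisopropylsilyloxy)phenyl]-3-[3,5-bis(triisopropylsilyloxy)phenyl]-7-{(E)-2-[3,5-bis(triisopropylsilyloxy)phenyl]ethenyl}-2,3-dihydro-1,4-benzodioxin-2-ol (racemic mixture of diastereomers) | OC1(c2ccc(O[Si](C(C)C)(C(C)C)C(C)C)c(O[Si](C(C)C)(C(C)C)C(C)C)c2)Oc2cc(/C=C/c3cc(O[Si](C(C)C)(C(C)C)C(C)C)cc(O[Si](C(C)C)(C(C)C)C(C)C)c3)ccc2OC1c1cc(O[Si](C(C)C)(C(C)C)C(C)C)cc(O[Si](C(C)C)(C(C)C)C(C)C)c1 | intermediate
16 | 2-[3,4-bis(triisopropylsilyloxy)phenyl]-3-[3,5-bis(triisopropylsilyloxy)phenyl]-7-{(E)-2-[3,5-bis(triisopropylsilyloxy)phenyl]ethenyl}-1,4-benzodioxine | C1(c2ccc(O[Si](C(C)C)(C(C)C)C(C)C)c(O[Si](C(C)C)(C(C)C)C(C)C)c2)=C(c2cc(O[Si](C(C)C)(C(C)C)C(C)C)cc(O[Si](C(C)C)(C(C)C)C(C)C)c2)Oc2ccc(/C=C/c3cc(O[Si](C(C)C)(C(C)C)C(C)C)cc(O[Si](C(C)C)(C(C)C)C(C)C)c3)cc2O1 | intermediate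
17 | (2R,3S)-2-[3,4-bis(triisopropylsilyloxy)phenyl]-3-[3,5-bis(triisopropylsilyloxy)phenyl]-7-{(E)-2-[3,5-bis(triisopropylsilyloxy)phenyl]ethenyl}-2,3-dihydro-1,4-benzodioxine (cis) | CC(C)[Si](Oc1cc(O[Si](C(C)C)(C(C)C)C(C)C)cc(/C=C/c2ccc3c(c2)O[C@H](c2ccc(O[Si](C(C)C)(C(C)C)C(C)C)c(O[Si](C(C)C)(C(C)C)C(C)C)c2)[C@H](c2cc(O[Si](C(C)C)(C(C)C)C(C)C)cc(O[Si](C(C)C)(C(C)C)C(C)C)c2)O3)c1)(C(C)C)C(C)C | intermediate
18 | CNP0283264.2, (2R,3S)-2-(3,4-dihydroxyphenyl)-3-(3,5-dihydroxyphenyl)-7-[(E)-2-(3,5-dihydroxyphenyl)ethenyl]-2,3-dihydro-1,4-benzodioxine (cis) | Oc1cc(O)cc(/C=C/c2ccc3c(c2)O[C@H](c2ccc(O)c(O)c2)[C@H](c2cc(O)cc(O)c2)O3)c1 | target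

Total step count: 11. Longest linear sequence: 9 steps (steps 1, 2, 3, 5, 6, 8, 9, 10, 11).

Steps most likely to fail

1. Step 10 (Proposed new method). What may go wrong is weak discrimination between the two Cb-epimeric ion pairs (low enantiomeric purity), an uncatalysed background reduction, or acid-promoted re-ionisation of the Ca–O bond of the product with drift from cis to trans. The fallback uses known chemistry, sets out from 15 and comes back at 17. Through its ring-opened keto-phenol tautomer, 15 is reduced by Noyori-type asymmetric transfer hydrogenation with dynamic kinetic resolution (RuCl[(R,R)-TsDPEN](p-cymene), HCO2H–Et3N, DMF, rt). By analogy with the benzoin-to-hydrobenzoin case this should give (1S,2S)-1-[3,4-bis(triisopropylsilyloxy)phenyl]-2-[3,5-bis(triisopropylsilyloxy)phenyl]-2-(4-{(E)-2-[3,5-bis(triisopropylsilyloxy)phenyl]ethenyl}-2-hydroxyphenoxy)ethanol F1. An intramolecular Mitsunobu etherification (PPh3, DIAD, THF, 0 °C) then joins the phenol oxygen to Ca with inversion and gives cis-configured 17.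

2. Step 9 (key step). What may go wrong is attack of the amide base on the benzoate, ortho-lithiation of ring C or ring A in place of benzylic deprotonation, or [1,2]-Wittig rearrangement of the benzylic anion before it is acylated. The fallback keeps the same ring-closing Ca–Cb bond formation but makes the Cb–H acidic with a temporary methoxycarbonyl group, so that a weak base suffices. It sets out from 6 and comes back at 15.
   - Purchased methyl 2-(3,5-dihydroxyphenyl)acetate F2 is silylated (TIPSCl, imidazole, DMF) to methyl 2-[3,5-bis(triisopropylsilyloxy)phenyl]acetate F3.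
   - Enolate bromination (LiN(SiMe3)2, THF, −78 °C; then NBS) gives methyl 2-bromo-2-[3,5-bis(triisopropylsilyloxy)phenyl]acetate F4.
   - 6 is alkylated at its 4-hydroxyl with F4 (NaHCO3, DMF, rt) to methyl 2-[3,5-bis(triisopropylsilyloxy)phenyl]-2-(4-formyl-2-hydroxyphenoxy)acetate F5.
   - Horner–Wadsworth–Emmons reaction with 5 (NaH, THF) gives methyl 2-[3,5-bis(triisopropylsilyloxy)phenyl]-2-(4-{(E)-2-[3,5-bis(triisopropylsilyloxy)phenyl]ethenyl}-2-hydroxyphenoxy)acetate F6.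
   - Esterification with 11 (DIC, DMAP) gives the 3,4-bis(triisopropylsilyloxy)benzoate of F6, diester F7.
   - A Dieckmann-type O-to-C acyl transfer (LiN(SiMe3)2, THF, −78 to 0 °C) closes ring B through Ca–Cb and gives methyl 3-[3,4-bis(triisopropylsilyloxy)phenyl]-2-[3,5-bis(triisopropylsilyloxy)phenyl]-6-{(E)-2-[3,5-bis(triisopropylsilyloxy)phenyl]ethenyl}-3-hydroxy-2,3-dihydro-1,4-benzodioxine-2-carboxylate F8.
   - Krapcho dealkoxycarbonylation of F8 (LiCl, DMSO–H2O, 130 °C) returns hemiketal 15.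

3. Step 11. What may go wrong is phenoxide-triggered opening of the Ca–O bond through a para-quinone methide of ring C, with epimerisation from cis to trans, and air oxidation of the free catechol during isolation. The fallback sets out from 17 and comes back at 18. Each phenoxide is trapped as it forms by desilylative acetylation (TBAF, Ac2O, THF, 0 °C), which gives the stable, chromatographable hexaacetate of 18, (2R,3S)-2-(3,4-diacetoxyphenyl)-3-(3,5-diacetoxyphenyl)-7-[(E)-2-(3,5-diacetoxyphenyl)ethenyl]-2,3-dihydro-1,4-benzodioxine F9. The acetates are then removed under near-neutral conditions (NH4OAc, MeOH–H2O, rt, argon) to give 18.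

Further compounds
F1 | step 10 | (1S,2S)-1-[3,4-bis(triisopropylsilyloxy)phenyl]-2-[3,5-bis(triisopropylsilyloxy)phenyl]-2-(4-{(E)-2-[3,5-bis(triisopropylsilyloxy)phenyl]ethenyl}-2-hydroxyphenoxy)ethanol | O[C@@H](c1ccc(O[Si](C(C)C)(C(C)C)C(C)C)c(O[Si](C(C)C)(C(C)C)C(C)C)c1)[C@H](c1cc(O[Si](C(C)C)(C(C)C)C(C)C)cc(O[Si](C(C)C)(C(C)C)C(C)C)c1)Oc1ccc(/C=C/c2cc(O[Si](C(C)C)(C(C)C)C(C)C)cc(O[Si](C(C)C)(C(C)C)C(C)C)c2)cc1O
F2 | step 9 | methyl 2-(3,5-dihydroxyphenyl)acetate (purchased) | COC(=O)Cc1cc(O)cc(O)c1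
F3 | step 9 | methyl 2-[3,5-bis(triisopropylsilyloxy)phenyl]acetate | COC(=O)Cc1cc(O[Si](C(C)C)(C(C)C)C(C)C)cc(O[Si](C(C)C)(C(C)C)C(C)C)c1
F4 | step 9 | methyl 2-bromo-2-[3,5-bis(triisopropylsilyloxy)phenyl]acetate | COC(=O)C(Br)c1cc(O[Si](C(C)C)(C(C)C)C(C)C)cc(O[Si](C(C)C)(C(C)C)C(C)C)c1
F5 | step 9 | methyl 2-[3,5-bis(triisopropylsilyloxy)phenyl]-2-(4-formyl-2-hydroxyphenoxy)acetate | COC(=O)C(Oc1ccc(C=O)cc1O)c1cc(O[Si](C(C)C)(C(C)C)C(C)C)cc(O[Si](C(C)C)(C(C)C)C(C)C)c1
F6 | step 9 | methyl 2-[3,5-bis(triisopropylsilyloxy)phenyl]-2-(4-{(E)-2-[3,5-bis(triisopropylsilyloxy)phenyl]ethenyl}-2-hydroxyphenoxy)acetate | COC(=O)C(Oc1ccc(/C=C/c2cc(O[Si](C(C)C)(C(C)C)C(C)C)cc(O[Si](C(C)C)(C(C)C)C(C)C)c2)cc1O)c1cc(O[Si](C(C)C)(C(C)C)C(C)C)cc(O[Si](C(C)C)(C(C)C)C(C)C)c1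
F7 | step 9 | 2-{1-[3,5-bis(triisopropylsilyloxy)phenyl]-2-methoxy-2-oxoethoxy}-5-{(E)-2-[3,5-bis(triisopropylsilyloxy)phenyl]ethenyl}phenyl 3,4-bis(triisopropylsilyloxy)benzoate | COC(=O)C(Oc1ccc(/C=C/c2cc(O[Si](C(C)C)(C(C)C)C(C)C)cc(O[Si](C(C)C)(C(C)C)C(C)C)c2)cc1OC(=O)c1ccc(O[Si](C(C)C)(C(C)C)C(C)C)c(O[Si](C(C)C)(C(C)C)C(C)C)c1)c1cc(O[Si](C(C)C)(C(C)C)C(C)C)cc(O[Si](C(C)C)(C(C)C)C(C)C)c1
F8 | step 9 | methyl 3-[3,4-bis(triisopropylsilyloxy)phenyl]-2-[3,5-bis(triisopropylsilyloxy)phenyl]-6-{(E)-2-[3,5-bis(triisopropylsilyloxy)phenyl]ethenyl}-3-hydroxy-2,3-dihydro-1,4-benzodioxine-2-carboxylate | COC(=O)C1(c2cc(O[Si](C(C)C)(C(C)C)C(C)C)cc(O[Si](C(C)C)(C(C)C)C(C)C)c2)Oc2ccc(/C=C/c3cc(O[Si](C(C)C)(C(C)C)C(C)C)cc(O[Si](C(C)C)(C(C)C)C(C)C)c3)cc2OC1(O)c1ccc(O[Si](C(C)C)(C(C)C)C(C)C)c(O[Si](C(C)C)(C(C)C)C(C)C)c1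
F9 | step 11 | (2R,3S)-2-(3,4-diacetoxyphenyl)-3-(3,5-diacetoxyphenyl)-7-[(E)-2-(3,5-diacetoxyphenyl)ethenyl]-2,3-dihydro-1,4-benzodioxine | CC(=O)Oc1cc(OC(C)=O)cc(/C=C/c2ccc3c(c2)O[C@H](c2ccc(OC(C)=O)c(OC(C)=O)c2)[C@H](c2cc(OC(C)=O)cc(OC(C)=O)c2)O3)c1
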